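The larch run ends at 62% of the substrate charged, and I read that row, like the last rows of the other earlier runs, as a count on the catalyst.

| flask | substrate | reagent | free catalyst | temperature | remark | time |
|---|---|---|---|---|---|---|
| maple | 0.50 M | 1.5 M | 2.7 mM | 5 °C | run made earlier |  |
| larch | 0.50 M | 1.5 M | 4.2 mM | 25 °C | run made earlier |  |
| cedar | 0.75 M | 1.5 M | 1.9 mM | 5 °C | run made earlier |  |
| alpha | 0.50 M | 1.50 M | 1.9 mM | 10 °C |  | 8.0 h |
| epsilon | 0.50 M | 1.50 M | 1.9 mM | 25 °C |  | 8.0 h |
| theta | 0.50 M | 1.50 M | 1.9 mM | 40 °C |  | 8.0 h |

- maple (time / h: target / %): 0.667: 0; 1.33: 2; 2.00: 6; 3.00: 12; 4.00: 17; 5.00: 26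
- larch (time / h: target / %): 0.333: 7; 0.667: 19; 1.00: 29; 1.33: 43; 2.00: 55; 2.50: 62
- cedar (time / h: target / %): 0.417: 3; 1.33: 1; 2.00: 3; 3.00: 4; 5.00: 15

(each reading ± 1.5 percentage points)



- the flask that comes out highest in amount of target, in percent of the substrate charged, or "all alike" when all lie within 1.5 percentage points (alpha / epsilon / theta / all alike)
- target at the end, in percent of the substrate charged, alpha
- target at the end, in percent of the substrate charged, epsilon
- target at the end, in percent of the substrate charged, theta

My count is the turnover number, the moles of target made per mole of free catalyst charged. The last larch row gives 73.8. The last maple row gives 48.1 and the last cedar row 59.2, so larch stands higher than both. These are readings with their scatter, and target is still rising at each last row.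

Row against row, the larch run gains 36 percentage points in 0.997 h, then 19 points in 1.17 h. Its count is therefore still climbing, but more slowly.

At the larch count, the catalyst charge of alpha, epsilon and theta makes 28.0% of their substrate. Every point above that asks for a higher count than the last larch row, so I judge any estimate for these flasks by the count it demands.

The forecast gives 38% for alpha, 75% for epsilon and 90% for theta, and so names theta highest. It reads the larch run as having “no clear slowing by 2.5 h”. Its epsilon and theta values ask for about 197 and 237 turns, more than the larch count.

The flasks give 37.7% for alpha, 54.9% for epsilon and 49.6% for theta, so epsilon comes out highest.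

    substrate + free catalyst → free catalyst + intermediate (k = 0.250 M⁻¹ s⁻¹, Ea = 43.0 kJ mol⁻¹)
    2 substrate → homo dimer (k = 2.00 × 10⁻⁶ M⁻¹ s⁻¹, Ea = 80.0 kJ mol⁻¹)
    reagent + free catalyst + intermediate → free catalyst + target (k = 0.120 M⁻² s⁻¹, Ea = 55.0 kJ mol⁻¹)
    free catalyst + target → spent catalyst (k = 0.00200 M⁻¹ s⁻¹, Ea = 65.0 kJ mol⁻¹)
    (constants at 40 °C)

Epsilon reaches 145 turns and theta 131. Both pass the larch 73.8 but stay below what the forecast asked. Theta already stands at 49.5% target after 4.00 h, with free catalyst down to 0.377% of its charge. The neighbour flask is theta with 57.9% of that catalyst charge. At theta's count it would make 28.7% of the substrate charged. It gives 38.7%, which is 176 turns, more than theta's.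

The data come from a simulation on assumed constants.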